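Read the leftover first: at 12.0 h the dusk run still holds 8.10% of left-handed substrate and right-handed substrate together, by difference from its two products. This is a dynamic kinetic resolution: free catalyst joins each substrate to coupling partner, and racemization catalyst exchanges the two substrates.

| setting | dusk | dawn | midnight | flask |
|---|---|---|---|---|
| left-handed substrate | 0.050 M | 0.050 M | 0.050 M | 0.050 M |
| right-handed substrate | 0.050 M | 0.050 M | 0.050 M | 0.050 M |
| coupling partner | 0.10 M | 0.10 M | 0.20 M | 0.100 M |
| free catalyst | 5 mM | 5 mM | 5 mM | 5.0 mM |
| racemization catalyst | 1.4 mM | 1.4 mM | 1.4 mM | 1.4 mM |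
| added ligand | 2.1 mM | 3.3 mM | 1.5 mM | 1.5 mM |
| remark | run made earlier | run made earlier | run made earlier |  |
| time |  |  |  | 12 h |

| run | time / h | left-handed product / % | right-handed product / % |
|---|---|---|---|
| dusk | 1.50 | 38.2 | 17.9 |
| dusk | 3.00 | 48.3 | 22.9 |
| dusk | 5.00 | 55.8 | 25.6 |
| dusk | 6.00 | 56.7 | 26.7 |
| dusk | 8.00 | 59.9 | 28.3 |
| dusk | 10.0 | 61.1 | 28.6 |
| dusk | 12.0 | 62.2 | 29.7 |
| dawn | 1.00 | 30.5 | 13.7 |
| dawn | 1.33 | 35.7 | 17.5 |
| dawn | 2.00 | 41.5 | 20.7 |
| dawn | 3.00 | 47.9 | 23.0 |
| dawn | 5.00 | 54.8 | 25.6 |
| dawn | 8.00 | 59.0 | 27.7 |
| dawn | 12.0 | 61.8 | 30.1 |
| midnight | 1.00 | 47.9 | 24.9 |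
| midnight | 3.00 | 63.8 | 32.1 |
| midnight | 6.00 | 66.3 | 34.0 |
| midnight | 8.00 | 66.4 | 33.3 |
| midnight | 12.0 | 66.1 | 34.1 |

(standard deviation of a reading: 0.5 percentage points)

- left-handed product and right-handed product together, in percent of the left-handed substrate and right-handed substrate charged together, at 12 h
- excess of left-handed product over right-handed product in the product at 12 h
- whether the exchange between left-handed substrate and right-handed substrate keeps pace with the reaction: how far the product's excess at 12 h gets from its value without exchange to its value with instant exchange (above 80% keeps pace, below 20% hardly takes part, else lags behind)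

- free catalyst is single-handed; left-handed substrate and right-handed substrate are mirror images of each other, charged as a racemate, each of them at the stated concentration
- what was read earlier has a scatter of 0.5 percentage points, one standard deviation
- an excess is the difference of the two amounts in percent of their sum
- an excess is below zero if the other one leads

Count turnovers. In the dusk run, the dawn run and the flask, the coupling partner charge equals the two substrates together, so both fall in step; if the rate goes with coupling partner times substrate at constant free catalyst, reacted part over leftover grows in proportion to time. The dusk run at 3.00 h gives 0.824 h⁻¹: the coupling count, reacted part over leftover per hour of run. Read it there, where the leftover of 28.8% is larger than 8.10% and scatter weighs less.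

Set the flask beside the dusk run: they differ in added ligand, 1.5 mM against 2.1 mM. The dawn run, at 3.3 mM, reads 0.812 h⁻¹ at the same hour, close to the dusk count, so carry the dusk count to the flask, though the flask's added ligand lies below the range of these two runs. My reckoning for the flask is 9.89 turns in 12 h, hence 90.8% reacted.

The dusk excess reads 36.2% at 1.50 h and 35.4% at 12.0 h. Its left-handed product, 62.2%, exceeds the 50.0% charged as left-handed substrate. So I expect the flask to end near 35.4%, with exchange keeping pace.

The forecast gives 92%, above mine, on the ground that “The rate does not change between 2.1 and 3.3 mM ligand”; for the excess it gives 35%, and for the exchange keeps pace.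

The flask gives 90.9% with excess 36.8%, and the exchange keeps pace, at 92% of the way.

    coupling partner + free catalyst + left-handed substrate → free catalyst + left-handed product (k = 39.0 L² mol⁻² min⁻¹)
    coupling partner + free catalyst + right-handed substrate → free catalyst + right-handed product (k = 17.0 L² mol⁻² min⁻¹)
    left-handed substrate + racemization catalyst ⇌ right-handed substrate + racemization catalyst, rate k3*[racemization catalyst]*[left-handed substrate] forward; the back reaction follows from the equilibrium constant (k = 54.0 L mol⁻¹ min⁻¹)
    racemization catalyst + added ligand ⇌ idle complex, settled at all times (K = 830 L mol⁻¹)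

With charged concentrations and forward steps taken singly, left-handed substrate has an exchange half-life of 0.15 h, against 1.2 h for coupling partner through left-handed product. The flask's count is 0.835 h⁻¹. Scale it by free catalyst for the neighbour charged with 0.013 M: 26.1 turns in 12 h give 96.3%, and that neighbour gives 96.3%.

(All runs come from a simulation for an exercise; noise was put on by code.)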